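**Strategy.** Everything rests on disconnecting C3–C4 of the pyranone (C) ring. C3 carries an enol-ether oxygen and C4 the ketone oxygen: two neighbouring oxygenated carbons, an acyloin minus two hydrogens, so both can be aldehyde carbons. A triazolylidene carbene converts the A-ring formyl carbon into an acyl-anion equivalent that adds to a side-chain aldehyde, forming C3–C4, the C ring and the C3 carbinol in one operation. The substrate is the tetra-O-benzyl dialdehyde 15, whose O1–C2 aryl ether already joins the 8-methoxylated A-ring salicylaldehyde to the B-ring arylacetaldehyde unit. Both halves grow from one phenol (4); acyloin dehydrogenation, 3-O-methylation and hydrogenolysis finish the target.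

Key step: step 12

Remark on the chemistry: the target has no stereocentre (a planar, achiral flavone), so there is no enantiomer to select. C2 and C3 are stereogenic only in compounds 12–16, which are carried as racemates, and both centres become sp2 in step 13.

**Step 1**
Reactants: 1 2,4-dihydroxybenzaldehyde
Product: 2 2,4-bis(benzyloxy)benzaldehyde
Conditions: BnBr (2.4 equiv), K2CO3, DMF, 60 °C
Reagents that add atoms: benzyl bromide, BrCc1ccccc1
Why: Williamson etherification with excess halide in DMF should alkylate both phenols, including the chelated ortho one.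

**Step 2**
Reactants: 2 2,4-bis(benzyloxy)benzaldehyde
Product: 4 2,4-bis(benzyloxy)phenol, via aryl formate 3 (not isolated)
Conditions: mCPBA, CH2Cl2, 0 °C → rt; then K2CO3 (cat.), MeOH, rt
Reagents that add atoms: mCPBA, O=C(OO)c1cccc(Cl)c1
Why: Baeyer–Villiger (Dakin-type) oxidation, in which the aryl group with ortho and para alkoxy donors should migrate in preference to hydride and the formate is then cleaved by methanolysis.

**Step 3**
Reactants: 4 2,4-bis(benzyloxy)phenol
Product: 5 3,5-bis(benzyloxy)-2-hydroxybenzaldehyde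
Conditions: MgCl2, Et3N, (CH2O)n, MeCN, reflux
Reagents that add atoms: paraformaldehyde (formaldehyde), C=O
Why: Magnesium-mediated ortho-formylation of a phenol (Casnati–Skattebøl reaction), in which the magnesium phenoxide delivers formaldehyde to the only free ortho carbon and a second formaldehyde takes the hydride to give the aldehyde.

**Step 4**
Reactants: 5 3,5-bis(benzyloxy)-2-hydroxybenzaldehyde
Product: 6 3,5-bis(benzyloxy)-2-methoxybenzaldehyde
Conditions: MeI, K2CO3, DMF, rt
Reagents that add atoms: iodomethane, CI
Why: Williamson O-methylation of the only free hydroxyl; this methoxy group becomes the 8-OMe of the target.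

**Step 5**
Reactants: 6 3,5-bis(benzyloxy)-2-methoxybenzaldehyde
Product: 8 3,5-bis(benzyloxy)-2-methoxyphenol, via aryl formate 7 (not isolated)
Conditions: mCPBA, CH2Cl2, 0 °C → rt; then K2CO3 (cat.), MeOH, rt
Reagents that add atoms: mCPBA, O=C(OO)c1cccc(Cl)c1
Why: Baeyer–Villiger oxidation of an ortho-alkoxybenzaldehyde, where the ortho methoxy group should support aryl migration, followed by formate methanolysis to the phenol with the OH next to the OMe.

**Step 6**
Reactants: 8 3,5-bis(benzyloxy)-2-methoxyphenol
Product: 9 4,6-bis(benzyloxy)-2-hydroxy-3-methoxybenzaldehyde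
Conditions: MgCl2, Et3N, (CH2O)n, MeCN, reflux
Reagents that add atoms: paraformaldehyde (formaldehyde), C=O
Why: Magnesium-mediated ortho-formylation again, directed to the single free ortho position, which is also activated by an ortho and a para benzyloxy group.

**Step 7**
Reactants: 4 2,4-bis(benzyloxy)phenol
Product: 10 2,4-bis(benzyloxy)-1-methoxybenzene
Conditions: MeI, K2CO3, acetone, reflux
Reagents that add atoms: iodomethane, CI
Why: Williamson O-methylation; this methoxy group becomes the 5'-OMe of the target.

**Step 8**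
Reactants: 10 2,4-bis(benzyloxy)-1-methoxybenzene, 11 ethyl glyoxylate
Product: 12 ethyl 2-[2,4-bis(benzyloxy)-5-methoxyphenyl]-2-hydroxyacetate (racemic)
Conditions: ethyl glyoxylate (toluene solution, 2 equiv), Yb(OTf)3 (10 mol%), CH2Cl2, rt
Reagents that add atoms: none
Why: Lewis-acid-catalysed Friedel–Crafts hydroxyalkylation, in which the arene should attack through the carbon para to one benzyloxy group and ortho to the other (the only doubly activated, unhindered site), the ester-bearing carbinol being too deactivated to arylate again under the mild catalyst; the new centre forms racemic, which suffices.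

**Step 9**
Reactants: 9 4,6-bis(benzyloxy)-2-hydroxy-3-methoxybenzaldehyde, 12 ethyl 2-[2,4-bis(benzyloxy)-5-methoxyphenyl]-2-hydroxyacetate (racemic)
Product: 13 ethyl 2-[2,4-bis(benzyloxy)-5-methoxyphenyl]-2-[3,5-bis(benzyloxy)-2-formyl-6-methoxyphenoxy]acetate (racemic)
Conditions: PPh3, DIAD, THF, 0 °C → rt
Reagents that add atoms: none
Why: Mitsunobu reaction, in which the chelated but acidic salicylaldehyde hydroxyl protonates the betaine and its phenoxide displaces the oxyphosphonium at the benzylic carbon next to the ester, forming the O1–C2 ether as a racemate.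

**Step 10**
Reactants: 13 ethyl 2-[2,4-bis(benzyloxy)-5-methoxyphenyl]-2-[3,5-bis(benzyloxy)-2-formyl-6-methoxyphenoxy]acetate (racemic)
Product: 14 2-[2,4-bis(benzyloxy)-5-methoxyphenyl]-2-[3,5-bis(benzyloxy)-2-(hydroxymethyl)-6-methoxyphenoxy]ethan-1-ol (racemic)
Conditions: LiAlH4, THF, 0 °C; basic (Fieser) work-up
Reagents that add atoms: none
Why: Hydride reduction of ester and aldehyde to the diol, with aryl and benzyl ethers inert and a basic work-up protecting the acid-labile trialkoxybenzylic carbinol.

**Step 11**
Reactants: 14 2-[2,4-bis(benzyloxy)-5-methoxyphenyl]-2-[3,5-bis(benzyloxy)-2-(hydroxymethyl)-6-methoxyphenoxy]ethan-1-ol (racemic)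
Product: 15 4,6-bis(benzyloxy)-2-{1-[2,4-bis(benzyloxy)-5-methoxyphenyl]-2-oxoethoxy}-3-methoxybenzaldehyde (racemic)
Conditions: Dess–Martin periodinane (2.6 equiv), pyridine, CH2Cl2, 0 °C → rt; used at once without chromatography
Reagents that add atoms: none
Why: Dess–Martin oxidation of both primary alcohols under pyridine buffering, conditions neutral enough to avoid ionisation of the electron-rich benzylic carbinol and over-oxidation of the enolisable α-aryloxy aldehyde.

**Step 12**
Reactants: 15 4,6-bis(benzyloxy)-2-{1-[2,4-bis(benzyloxy)-5-methoxyphenyl]-2-oxoethoxy}-3-methoxybenzaldehyde (racemic)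
Product: 16 5,7-bis(benzyloxy)-2-[2,4-bis(benzyloxy)-5-methoxyphenyl]-3-hydroxy-8-methoxychroman-4-one (racemic, mixture of 2,3-cis and 2,3-trans isomers)
Conditions: 2-(pentafluorophenyl)-6,7-dihydro-5H-pyrrolo[2,1-c][1,2,4]triazol-2-ium tetrafluoroborate (20 mol%), i-Pr2NEt (15 mol%), degassed toluene (0.01 M), Ar, rt → 40 °C
Reagents that add atoms: none
Why: The triazolylidene adds to the A-ring formyl carbon (future C4), proton transfer gives the enaminol (acyl-anion equivalent), this attacks the side-chain aldehyde carbon (future C3), and proton transfer with loss of the carbene releases the α-hydroxy ketone. The closest known reactions are the carbene-catalysed intramolecular crossed benzoin cyclisations of O-tethered salicylaldehyde keto-ethers to 3-hydroxychroman-4-ones and the triazolylidene-catalysed crossed acyloin couplings of ortho-substituted aryl aldehydes (donor) with aliphatic aldehydes (acceptor). The pyranone ring closes in a 6-exo-trig mode onto the aldehyde C=O. The new C3 centre is set only relative to C2 by the substrate (the 2,3-trans isomer with both groups equatorial should prevail, since C3 can epimerise next to the ketone), and no control is needed because C2 and C3 become sp2 in step 13. The step needs chemoselectivity: the six-membered tether and high dilution favour ring closure over dimerisation, the more acidic benzylic C–H of the aryl carbinol adduct and the α-branching of the side-chain aldehyde favour donor formation at the aryl aldehyde, and keeping the amine below the azolium loading limits enolisation and aldol closure of the α-aryloxy aldehyde. Should the carbene activate the side-chain aldehyde and close in the opposite sense, the isomeric 4-hydroxychroman-3-one should feed the same flavonol in step 13.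

**Step 13**
Reactants: 16 5,7-bis(benzyloxy)-2-[2,4-bis(benzyloxy)-5-methoxyphenyl]-3-hydroxy-8-methoxychroman-4-one (racemic, diastereomer mixture)
Product: 17 5,7-bis(benzyloxy)-2-[2,4-bis(benzyloxy)-5-methoxyphenyl]-3-hydroxy-8-methoxy-4H-chromen-4-one
Conditions: I2 (0.2 equiv), DMSO, 100 °C
Reagents that add atoms: none
Why: Iodine/DMSO dehydrogenation of a dihydroflavonol (α-iodination of the enolised acyloin, loss of HI to the 3,4-dione and enolisation to the aromatic pyranone), which should converge both diastereomers and erase the C2 and C3 stereocentres.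

**Step 14**
Reactants: 17 5,7-bis(benzyloxy)-2-[2,4-bis(benzyloxy)-5-methoxyphenyl]-3-hydroxy-8-methoxy-4H-chromen-4-one
Product: 18 5,7-bis(benzyloxy)-2-[2,4-bis(benzyloxy)-5-methoxyphenyl]-3,8-dimethoxy-4H-chromen-4-one
Conditions: MeI, K2CO3, acetone, reflux
Reagents that add atoms: iodomethane, CI
Why: Williamson O-methylation of the 3-hydroxyl, the only free hydroxyl in the molecule.

**Step 15**
Reactants: 18 5,7-bis(benzyloxy)-2-[2,4-bis(benzyloxy)-5-methoxyphenyl]-3,8-dimethoxy-4H-chromen-4-one
Product: 19 5,7-dihydroxy-2-(2,4-dihydroxy-5-methoxyphenyl)-3,8-dimethoxy-4H-chromen-4-one (5,7,2',4'-tetrahydroxy-3,8,5'-trimethoxyflavone)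
Conditions: H2 (1 atm), 10% Pd/C, THF–MeOH, rt
Reagents that add atoms: none
Why: Catalytic hydrogenolysis should cleave the four aryl benzyl ethers while the methyl ethers and the conjugated pyranone double bond stay intact under these mild conditions.

**Compound list**

1 | 2,4-dihydroxybenzaldehyde | O=Cc1ccc(O)cc1O | starting material
2 | 2,4-bis(benzyloxy)benzaldehyde | O=Cc1ccc(OCc2ccccc2)cc1OCc1ccccc1 | intermediate
3 | 2,4-bis(benzyloxy)phenyl formate | O=COc1ccc(OCc2ccccc2)cc1OCc1ccccc1 | intermediate (not isolated)
4 | 2,4-bis(benzyloxy)phenol | Oc1ccc(OCc2ccccc2)cc1OCc1ccccc1 | intermediate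
5 | 3,5-bis(benzyloxy)-2-hydroxybenzaldehyde | O=Cc1cc(OCc2ccccc2)cc(OCc2ccccc2)c1O | intermediate
6 | 3,5-bis(benzyloxy)-2-methoxybenzaldehyde | O=Cc1cc(OCc2ccccc2)cc(OCc2ccccc2)c1OC | intermediate
7 | 3,5-bis(benzyloxy)-2-methoxyphenyl formate | O=COc1cc(OCc2ccccc2)cc(OCc2ccccc2)c1OC | intermediate (not isolated)
8 | 3,5-bis(benzyloxy)-2-methoxyphenol | Oc1cc(OCc2ccccc2)cc(OCc2ccccc2)c1OC | intermediate
9 | 4,6-bis(benzyloxy)-2-hydroxy-3-methoxybenzaldehyde | O=Cc1c(O)c(OC)c(OCc2ccccc2)cc1OCc1ccccc1 | intermediate
10 | 2,4-bis(benzyloxy)-1-methoxybenzene | COc1ccc(OCc2ccccc2)cc1OCc1ccccc1 | intermediate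
11 | ethyl glyoxylate | CCOC(=O)C=O | starting material
12 | ethyl 2-[2,4-bis(benzyloxy)-5-methoxyphenyl]-2-hydroxyacetate (racemic) | CCOC(=O)C(O)c1cc(OC)c(OCc2ccccc2)cc1OCc1ccccc1 | intermediate
13 | ethyl 2-[2,4-bis(benzyloxy)-5-methoxyphenyl]-2-[3,5-bis(benzyloxy)-2-formyl-6-methoxyphenoxy]acetate (racemic) | CCOC(=O)C(Oc1c(C=O)c(OCc2ccccc2)cc(OCc2ccccc2)c1OC)c1cc(OC)c(OCc2ccccc2)cc1OCc1ccccc1 | intermediate
14 | 2-[2,4-bis(benzyloxy)-5-methoxyphenyl]-2-[3,5-bis(benzyloxy)-2-(hydroxymethyl)-6-methoxyphenoxy]ethan-1-ol (racemic) | OCC(Oc1c(CO)c(OCc2ccccc2)cc(OCc2ccccc2)c1OC)c1cc(OC)c(OCc2ccccc2)cc1OCc1ccccc1 | intermediate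
15 | 4,6-bis(benzyloxy)-2-{1-[2,4-bis(benzyloxy)-5-methoxyphenyl]-2-oxoethoxy}-3-methoxybenzaldehyde (racemic) | O=CC(Oc1c(C=O)c(OCc2ccccc2)cc(OCc2ccccc2)c1OC)c1cc(OC)c(OCc2ccccc2)cc1OCc1ccccc1 | intermediate
16 | 5,7-bis(benzyloxy)-2-[2,4-bis(benzyloxy)-5-methoxyphenyl]-3-hydroxy-8-methoxychroman-4-one (racemic, cis/trans mixture at C2/C3) | COc1cc(C2Oc3c(OC)c(OCc4ccccc4)cc(OCc4ccccc4)c3C(=O)C2O)c(OCc2ccccc2)cc1OCc1ccccc1 | intermediate
17 | 5,7-bis(benzyloxy)-2-[2,4-bis(benzyloxy)-5-methoxyphenyl]-3-hydroxy-8-methoxy-4H-chromen-4-one | COc1cc(-c2oc3c(OC)c(OCc4ccccc4)cc(OCc4ccccc4)c3c(=O)c2O)c(OCc2ccccc2)cc1OCc1ccccc1 | intermediate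
18 | 5,7-bis(benzyloxy)-2-[2,4-bis(benzyloxy)-5-methoxyphenyl]-3,8-dimethoxy-4H-chromen-4-one | COc1cc(-c2oc3c(OC)c(OCc4ccccc4)cc(OCc4ccccc4)c3c(=O)c2OC)c(OCc2ccccc2)cc1OCc1ccccc1 | intermediate
19 | 5,7-dihydroxy-2-(2,4-dihydroxy-5-methoxyphenyl)-3,8-dimethoxy-4H-chromen-4-one (achiral) | COc1cc(-c2oc3c(OC)c(O)cc(O)c3c(=O)c2OC)c(O)cc1O | target

**Step count**

Total: 15 steps. Longest linear sequence: 13 steps (steps 1–6, then 9–15).

**Steps most likely to fail**

Step 12. The carbene may engage the side-chain aldehyde first, and the resulting acyl-anion equivalent can expel the A-ring aryloxide (an internal redox that breaks the O1–C2 ether). Alternatively the amine may enolise the α-aryloxy aldehyde, which then closes onto the aryl aldehyde in an aldol sense. The fallback joins the same two carbons reductively and sets out from 15. Samarium diiodide in THF/t-BuOH at −78 °C should reduce the more easily reduced aryl aldehyde to its ketyl, which adds to the neighbouring aldehyde in an intramolecular pinacol coupling to give 5,7-bis(benzyloxy)-2-[2,4-bis(benzyloxy)-5-methoxyphenyl]-8-methoxychromane-3,4-diol F1. IBX in DMSO, an oxidant that does not cleave 1,2-diols, should then take both carbinols to the 3,4-dione, whose enol is flavonol 17. The route is rejoined at 17, and step 14 follows.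

Step 9. The hindered, chelated phenol may capture the activated carbinol too slowly, so that ionisation of the electron-rich benzylic oxyphosphonium and alkylation of the hydrazide take over. The fallback sets out from 12 and uses a preformed electrophile. PBr3 in CH2Cl2 at 0 °C should give ethyl 2-[2,4-bis(benzyloxy)-5-methoxyphenyl]-2-bromoacetate F2, used crude. Williamson alkylation of phenol 9 with F2 (Cs2CO3, MeCN, rt, kept mild to avoid aldol closure of the product) should give 13, where the route is rejoined.

Step 11. The diol carries a 2,4,6-trioxygenated benzylic carbinol that ionises easily, and the product has a doubly activated α-hydrogen. Material may therefore be lost by benzylic ionisation and oligomerisation during oxidation, or by enolisation and hydration of the new aldehyde on work-up. The fallback avoids the diol and the double oxidation and sets out from 13. Trimethyl orthoformate with catalytic PPTS in MeOH should mask the aryl aldehyde as ethyl 2-[2,4-bis(benzyloxy)-5-methoxyphenyl]-2-[3,5-bis(benzyloxy)-2-(dimethoxymethyl)-6-methoxyphenoxy]acetate F3. DIBAL-H in toluene at −78 °C should stop at the aldehyde stage of the α-aryloxy ester, giving 2-[2,4-bis(benzyloxy)-5-methoxyphenyl]-2-[3,5-bis(benzyloxy)-2-(dimethoxymethyl)-6-methoxyphenoxy]acetaldehyde F4. Wet silica gel or dilute oxalic acid in moist CH2Cl2 should then cleave the very labile electron-rich aryl acetal to give 15, where the route is rejoined.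

**Further compounds**

F1 | step 12 | 5,7-bis(benzyloxy)-2-[2,4-bis(benzyloxy)-5-methoxyphenyl]-8-methoxychromane-3,4-diol (racemic, diastereomer mixture) | COc1cc(C2Oc3c(OC)c(OCc4ccccc4)cc(OCc4ccccc4)c3C(O)C2O)c(OCc2ccccc2)cc1OCc1ccccc1
F2 | step 9 | ethyl 2-[2,4-bis(benzyloxy)-5-methoxyphenyl]-2-bromoacetate (racemic) | CCOC(=O)C(Br)c1cc(OC)c(OCc2ccccc2)cc1OCc1ccccc1
F3 | step 11 | ethyl 2-[2,4-bis(benzyloxy)-5-methoxyphenyl]-2-[3,5-bis(benzyloxy)-2-(dimethoxymethyl)-6-methoxyphenoxy]acetate (racemic) | CCOC(=O)C(Oc1c(C(OC)OC)c(OCc2ccccc2)cc(OCc2ccccc2)c1OC)c1cc(OC)c(OCc2ccccc2)cc1OCc1ccccc1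
F4 | step 11 | 2-[2,4-bis(benzyloxy)-5-methoxyphenyl]-2-[3,5-bis(benzyloxy)-2-(dimethoxymethyl)-6-methoxyphenoxy]acetaldehyde (racemic) | O=CC(Oc1c(C(OC)OC)c(OCc2ccccc2)cc(OCc2ccccc2)c1OC)c1cc(OC)c(OCc2ccccc2)cc1OCc1ccccc1
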